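**Plan**

1. Locants: the chain is numbered C1–C15 from the free CH2OH end (C7 bears CH2OAc, C11 the methyl group); the oxolane consists of O, C12 (CH), C13 (CH2), C14 (CHOH) and C15 (CMe2).
2. Retrosynthesis: the C6=C7 double bond (Z-selective Ando olefination) and then the C7–C8 bond (phosphonoacetate alkylation) are cut, giving a C1–C6 aldehyde from geraniol and a C8–C15 iodide; in the iodide C8–C13 come from (R)-citronellal (its C1/C2 are C13/C12) and C14/C15 from an isobutenyl Grignard reagent.
3. Ring: the oxolane is traced back through its C12=C13 enol ether/C14 alcohol and the C13–C14 oxirane to a 2,5-dihydrofuran, which arises by ring expansion of the C12/C13 oxirane carrying a 2-methylprop-1-enyl group. This is possible because the ring oxygen lies between a CH (C12) and a CMe2 (C15) joined by the two-carbon unit C13–C14, i.e. the O–C–C=C–C array of a dihydrofuran in which the allylic C13–O bond of the oxirane is exchanged for an O–C15 bond.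
4. Forward order: chlorination, Grignard addition and closure give the oxirane; ring expansion builds the five-membered ring; C14 is oxygenated, the isopropylidene end is clipped to the C8 iodide, and the two halves are joined last.
5. Stereochemistry: C11 from (R)-citronellal; C12 by catalyst-controlled α-chlorination (inverted on oxirane closure, untouched by the ring expansion); C14 relayed from C12 by anti epoxidation; C12 then passes through sp2 and is re-set from the C14 hydroxyl by directed hydrogenation; 2E from geraniol, 6Z from the olefination.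

Key step: step 3

Assumption: (2R,5R)-2,5-diphenylpyrrolidine is taken as the catalyst enantiomer that delivers the (2S)-chloro aldehyde; should the sense be the opposite, the (2S,5S) catalyst is used in step 1.

**Route**

Step 1
Reactants: 1 (R)-citronellal
Product: 2 (2S,3R)-2-chloro-3,7-dimethyloct-6-enal
Conditions: NCS (1.3 equiv), (2R,5R)-2,5-diphenylpyrrolidine (10 mol %), CH2Cl2, 0 °C to rt; pentane, filtration; used crude
Reagents that add atoms: N-chlorosuccinimide, ClN1C(=O)CCC1=O
Why: Organocatalytic enamine α-chlorination of an aldehyde, in which the C2-symmetric amine shields one enamine face so that the new C–Cl centre (later C12) is set by the catalyst and not by the β-methyl group, and the enamine reacts with NCS much faster than the trisubstituted alkene does.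

Step 2
Reactants: 2 (2S,3R)-2-chloro-3,7-dimethyloct-6-enal; 3 (2-methylprop-1-en-1-yl)magnesium bromide
Product: 5 (2R,3R)-2-[(2R)-6-methylhept-5-en-2-yl]-3-(2-methylprop-1-en-1-yl)oxirane, via chlorohydrin 4 (not isolated)
Conditions: 3 (1.3 equiv), THF, −78 °C; then KOH, EtOH, 0 °C to rt
Reagents that add atoms: none
Why: Alkenyl Grignard addition to an α-chloro aldehyde (Cornforth-type, mainly anti) followed by Williamson closure with inversion at the chlorine-bearing carbon, which fixes C12; the carbinol centre C13 is erased in step 3, so its epimer is carried along and converges.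

Step 3
Reactants: 5 (2R,3R)-2-[(2R)-6-methylhept-5-en-2-yl]-3-(2-methylprop-1-en-1-yl)oxirane
Product: 6 (5R)-2,2-dimethyl-5-[(2R)-6-methylhept-5-en-2-yl]-2,5-dihydrofuran
Conditions: Cu(hfacac)2 (5 mol %), toluene, 110 °C
Reagents that add atoms: none
Why: Copper-catalysed ring expansion of a vinyl oxirane: the Lewis-acidic copper centre activates the oxirane, the allylic C13–O bond is cleaved with the help of the trisubstituted alkene, and the oxygen, still bonded to C12, is re-attached to the Me2C terminus C15 (collapse of an alkoxide/allyl-copper pair or C–O reductive elimination from a six-membered oxa-cuprate) while the double bond moves to C13=C14. The closest known reaction type is the Cu(hfacac)2-catalysed rearrangement of alkenyl oxiranes to 2,5-dihydrofurans. The five-membered ring is closed by O–C15 bond formation, formally a 5-endo closure of the alkoxide onto the allyl terminus, while the three-membered ring is opened. No stereocentre is created: C12 keeps its configuration because its C–O bond is never broken, C13 becomes sp2 so that both epimers of 5 converge, and C15 carries two methyl groups. The step needs cleavage of the allylic C–O bond only and ring closure in place of proton loss to a dienol or hydride shift to a ketone; the first is secured because only the C13–O bond is allylic and its cleavage gives a dimethyl-stabilised allyl unit, the second by the tethered oxygen facing a tertiary, strongly electrophilic terminus in a non-protic, weakly Lewis-acidic medium.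

Step 4
Reactants: 6 (5R)-2,2-dimethyl-5-[(2R)-6-methylhept-5-en-2-yl]-2,5-dihydrofuran
Product: 7 (1R,4R,5R)-4-[(2R)-4-(3,3-dimethyloxiran-2-yl)butan-2-yl]-2,2-dimethyl-3,6-dioxabicyclo[3.1.0]hexane
Conditions: dimethyldioxirane (3 equiv, acetone solution), CH2Cl2, 0 °C to rt
Reagents that add atoms: dimethyldioxirane, CC1(C)OO1
Why: Dioxirane epoxidation of both alkenes, where oxygen is delivered to the flat dihydrofuran on the face opposite the branched C12 substituent (this sets the C14–O centre), any syn-oxirane cannot react in step 6, and the side-chain oxirane (mixture of epimers) is only a mask for the C8 aldehyde.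

Step 5
Reactants: 7 (1R,4R,5R)-4-[(2R)-4-(3,3-dimethyloxiran-2-yl)butan-2-yl]-2,2-dimethyl-3,6-dioxabicyclo[3.1.0]hexane
Product: 9 (4R)-4-[(1R,4R,5R)-2,2-dimethyl-3,6-dioxabicyclo[3.1.0]hexan-4-yl]pentan-1-ol, via aldehyde 8 (not isolated)
Conditions: H5IO6 (1.1 equiv), THF/Et2O, 0 °C; filtration; then NaBH4, MeOH, 0 °C
Reagents that add atoms: none
Why: Periodic acid opens the electron-rich trisubstituted oxirane at its tertiary carbon and cleaves the glycol to aldehyde and acetone, whereas the ring-fused oxirane (secondary carbons, β-oxygen, quaternary neighbour) is inert at 0 °C; borohydride then reduces only the aldehyde.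

Step 6
Reactants: 9 (4R)-4-[(1R,4R,5R)-2,2-dimethyl-3,6-dioxabicyclo[3.1.0]hexan-4-yl]pentan-1-ol
Product: 10 (3R)-5-[(2R)-5-hydroxypentan-2-yl]-2,2-dimethyl-2,3-dihydrofuran-3-ol
Conditions: Et2Al(TMP) (4 equiv, from LiTMP and Et2AlCl), toluene, 0 °C to rt; Rochelle salt work-up; Et3N-deactivated silica
Reagents that add atoms: none
Why: Aluminium amide isomerisation of an oxirane to an allylic alcohol by syn β-elimination: the only β-hydrogen is C12–H (C15 is quaternary) and in the anti-oxirane it is cis to the oxirane oxygen, so the C13–O bond breaks, the oxygen stays on C14 with its configuration, and C12 becomes sp2.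

Step 7
Reactants: 10 (3R)-5-[(2R)-5-hydroxypentan-2-yl]-2,2-dimethyl-2,3-dihydrofuran-3-ol
Product: 11 (3R,5S)-5-[(2R)-5-hydroxypentan-2-yl]-2,2-dimethyloxolan-3-ol
Conditions: H2 (50 bar), [Rh(nbd)(dppb)]BF4 (5 mol %), THF, rt, acid-free glassware
Reagents that add atoms: none
Why: Hydroxyl-directed homogeneous hydrogenation of a cyclic allylic alcohol, in which the cationic rhodium binds the C14 hydroxyl and delivers both hydrogens to the C12=C13 enol ether from that face, so the new C12 centre carries its side chain trans to the hydroxyl.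

Step 8
Reactants: 11 (3R,5S)-5-[(2R)-5-hydroxypentan-2-yl]-2,2-dimethyloxolan-3-ol
Product: 12 (3R,5S)-5-[(2R)-5-iodopentan-2-yl]-2,2-dimethyloxolan-3-ol
Conditions: I2 (1.1 equiv), PPh3, imidazole, CH2Cl2, 0 °C
Reagents that add atoms: iodine, II
Why: Appel-type iodination that converts the primary alcohol, while the secondary hydroxyl next to the quaternary carbon is too hindered to form the alkoxyphosphonium salt at 0 °C.

Step 9
Reactants: 12 (3R,5S)-5-[(2R)-5-iodopentan-2-yl]-2,2-dimethyloxolan-3-ol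
Product: 13 triethyl{[(3R,5S)-5-[(2R)-5-iodopentan-2-yl]-2,2-dimethyloxolan-3-yl]oxy}silane
Conditions: TESOTf, 2,6-lutidine, CH2Cl2, −78 °C
Reagents that add atoms: triethylsilyl trifluoromethanesulfonate, CC[Si](CC)(CC)OS(=O)(=O)C(F)(F)F
Why: Silylation of a hindered secondary alcohol with a silyl triflate and a hindered pyridine base, to which the alkyl iodide is inert.

Step 10
Reactants: 13 triethyl{[(3R,5S)-5-[(2R)-5-iodopentan-2-yl]-2,2-dimethyloxolan-3-yl]oxy}silane; 14 ethyl 2-[bis(2-methylphenoxy)phosphoryl]acetate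
Product: 15 ethyl (6R)-2-[bis(2-methylphenoxy)phosphoryl]-6-[(2S,4R)-5,5-dimethyl-4-(triethylsilyloxy)oxolan-2-yl]heptanoate
Conditions: 14 (3 equiv), NaH (3 equiv), DMSO, rt; then 13, 50 °C
Reagents that add atoms: none
Why: SN2 alkylation of a stabilised phosphonoacetate anion with a primary iodide, where the excess of the inexpensive phosphonate suppresses dialkylation and the new centre at C7 (mixture of epimers) is removed in step 14.

Step 11
Reactants: 16 geraniol
Product: 17 tert-butyl{[(2E)-3,7-dimethylocta-2,6-dien-1-yl]oxy}dimethylsilane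
Conditions: TBSCl, imidazole, DMF, rt
Reagents that add atoms: tert-butyldimethylsilyl chloride, CC(C)(C)[Si](C)(C)Cl
Why: Standard silylation of the primary allylic alcohol.

Step 12
Reactants: 17 tert-butyl{[(2E)-3,7-dimethylocta-2,6-dien-1-yl]oxy}dimethylsilane
Product: 18 tert-butyl{[(2E)-5-(3,3-dimethyloxiran-2-yl)-3-methylpent-2-en-1-yl]oxy}dimethylsilane
Conditions: mCPBA (1.0 equiv), NaHCO3, CH2Cl2, −20 °C
Reagents that add atoms: 3-chloroperbenzoic acid, OOC(=O)c1cccc(Cl)c1
Why: Chemoselective Prilezhaev epoxidation, because the distal alkene is more nucleophilic than the 2,3-alkene, which is deactivated by the allylic C–O bond.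

Step 13
Reactants: 18 tert-butyl{[(2E)-5-(3,3-dimethyloxiran-2-yl)-3-methylpent-2-en-1-yl]oxy}dimethylsilane
Product: 19 (4E)-6-[(tert-butyldimethylsilyl)oxy]-4-methylhex-4-enal
Conditions: H5IO6 (1.1 equiv), THF/Et2O, 0 °C, short reaction time
Reagents that add atoms: none
Why: Periodic acid opens the trisubstituted oxirane and cleaves the glycol to the aldehyde and acetone, and the 2E alkene and the silyl ether survive the brief cold treatment.

Step 14
Reactants: 15 ethyl (6R)-2-[bis(2-methylphenoxy)phosphoryl]-6-[(2S,4R)-5,5-dimethyl-4-(triethylsilyloxy)oxolan-2-yl]heptanoate; 19 (4E)-6-[(tert-butyldimethylsilyl)oxy]-4-methylhex-4-enal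
Product: 20 ethyl (2Z,6E)-8-[(tert-butyldimethylsilyl)oxy]-2-{(4R)-4-[(2S,4R)-5,5-dimethyl-4-(triethylsilyloxy)oxolan-2-yl]pentyl}-6-methylocta-2,6-dienoate
Conditions: NaH, THF, 0 °C; then 19, −78 to 0 °C
Reagents that add atoms: none
Why: Horner–Wadsworth–Emmons olefination in the Ando variant, in which the aryloxy groups on phosphorus speed up collapse of the first-formed oxaphosphetane so that the kinetic (Z)-α-alkyl enoate forms, with the ester cis to the C5 methylene as required for the later CH2OAc group.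

Step 15
Reactants: 20 ethyl (2Z,6E)-8-[(tert-butyldimethylsilyl)oxy]-2-{(4R)-4-[(2S,4R)-5,5-dimethyl-4-(triethylsilyloxy)oxolan-2-yl]pentyl}-6-methylocta-2,6-dienoate
Product: 21 (2Z,6E)-8-[(tert-butyldimethylsilyl)oxy]-2-{(4R)-4-[(2S,4R)-5,5-dimethyl-4-(triethylsilyloxy)oxolan-2-yl]pentyl}-6-methylocta-2,6-dien-1-ol
Conditions: DIBAL-H (2.5 equiv), CH2Cl2, −78 °C; Rochelle salt
Reagents that add atoms: none
Why: DIBAL-H reduces the conjugated ester to the allylic alcohol without 1,4-reduction or loss of olefin geometry and leaves both silyl ethers intact.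

Step 16
Reactants: 21 (2Z,6E)-8-[(tert-butyldimethylsilyl)oxy]-2-{(4R)-4-[(2S,4R)-5,5-dimethyl-4-(triethylsilyloxy)oxolan-2-yl]pentyl}-6-methylocta-2,6-dien-1-ol
Product: 22 (2Z,6E)-8-[(tert-butyldimethylsilyl)oxy]-2-{(4R)-4-[(2S,4R)-5,5-dimethyl-4-(triethylsilyloxy)oxolan-2-yl]pentyl}-6-methylocta-2,6-dien-1-yl acetate
Conditions: Ac2O, pyridine, DMAP (cat.), CH2Cl2, 0 °C
Reagents that add atoms: acetic anhydride, CC(=O)OC(C)=O
Why: DMAP-catalysed acylation of the only free hydroxyl, which differentiates the C7 hydroxymethyl group from the still silylated C1 alcohol.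

Step 17
Reactants: 22 (2Z,6E)-8-[(tert-butyldimethylsilyl)oxy]-2-{(4R)-4-[(2S,4R)-5,5-dimethyl-4-(triethylsilyloxy)oxolan-2-yl]pentyl}-6-methylocta-2,6-dien-1-yl acetate
Product: 23 (2Z,6E)-8-hydroxy-2-{(4R)-4-[(2S,4R)-4-hydroxy-5,5-dimethyloxolan-2-yl]pentyl}-6-methylocta-2,6-dien-1-yl acetate (CNP0295947.1)
Conditions: HF·pyridine, pyridine, THF, 0 °C to rt
Reagents that add atoms: none
Why: Fluoride-mediated cleavage of both silyl ethers under buffered conditions that neither cleave nor shift the allylic acetate and touch no stereocentre.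

**Compound list**

1 | (R)-citronellal, (3R)-3,7-dimethyloct-6-enal | CC(C)=CCC[C@@H](C)CC=O | starting material
2 | (2S,3R)-2-chloro-3,7-dimethyloct-6-enal | CC(C)=CCC[C@@H](C)[C@@H](C=O)Cl | intermediate
3 | (2-methylprop-1-en-1-yl)magnesium bromide | CC(C)=C[Mg]Br | starting material
4 | (4R,5S,6R)-5-chloro-2,6,10-trimethylundeca-2,9-dien-4-ol (anti chlorohydrin, main epimer at C4; not isolated) | CC(C)=CCC[C@@H](C)[C@@H]([C@H](O)C=C(C)C)Cl | intermediate
5 | (2R,3R)-2-[(2R)-6-methylhept-5-en-2-yl]-3-(2-methylprop-1-en-1-yl)oxirane (trans, main isomer) | CC(C)=CCC[C@@H](C)[C@H]1O[C@@H]1C=C(C)C | intermediate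
6 | (5R)-2,2-dimethyl-5-[(2R)-6-methylhept-5-en-2-yl]-2,5-dihydrofuran | CC(C)=CCC[C@@H](C)[C@@H]1C=CC(C)(C)O1 | intermediate
7 | (1R,4R,5R)-4-[(2R)-4-(3,3-dimethyloxiran-2-yl)butan-2-yl]-2,2-dimethyl-3,6-dioxabicyclo[3.1.0]hexane (ring oxirane trans to the side chain; side-chain oxirane as epimers) | CC1(C)OC1CC[C@@H](C)[C@H]2OC(C)(C)[C@@H]3O[C@H]23 | intermediate
8 | (4R)-4-[(1R,4R,5R)-2,2-dimethyl-3,6-dioxabicyclo[3.1.0]hexan-4-yl]pentanal (not isolated) | O=CCC[C@@H](C)[C@H]1OC(C)(C)[C@@H]2O[C@H]12 | intermediate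
9 | (4R)-4-[(1R,4R,5R)-2,2-dimethyl-3,6-dioxabicyclo[3.1.0]hexan-4-yl]pentan-1-ol | OCCC[C@@H](C)[C@H]1OC(C)(C)[C@@H]2O[C@H]12 | intermediate
10 | (3R)-5-[(2R)-5-hydroxypentan-2-yl]-2,2-dimethyl-2,3-dihydrofuran-3-ol | OCCC[C@@H](C)C1=C[C@@H](O)C(C)(C)O1 | intermediate
11 | (3R,5S)-5-[(2R)-5-hydroxypentan-2-yl]-2,2-dimethyloxolan-3-ol | OCCC[C@@H](C)[C@@H]1C[C@@H](O)C(C)(C)O1 | intermediate
12 | (3R,5S)-5-[(2R)-5-iodopentan-2-yl]-2,2-dimethyloxolan-3-ol | ICCC[C@@H](C)[C@@H]1C[C@@H](O)C(C)(C)O1 | intermediate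
13 | triethyl{[(3R,5S)-5-[(2R)-5-iodopentan-2-yl]-2,2-dimethyloxolan-3-yl]oxy}silane | ICCC[C@@H](C)[C@@H]1C[C@@H](O[Si](CC)(CC)CC)C(C)(C)O1 | intermediate
14 | ethyl 2-[bis(2-methylphenoxy)phosphoryl]acetate | CCOC(=O)CP(=O)(Oc1ccccc1C)Oc1ccccc1C | starting material
15 | ethyl (6R)-2-[bis(2-methylphenoxy)phosphoryl]-6-[(2S,4R)-5,5-dimethyl-4-(triethylsilyloxy)oxolan-2-yl]heptanoate (epimers at C2) | CCOC(=O)C(CCC[C@@H](C)[C@@H]1C[C@@H](O[Si](CC)(CC)CC)C(C)(C)O1)P(=O)(Oc1ccccc1C)Oc1ccccc1C | intermediate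
16 | geraniol, (2E)-3,7-dimethylocta-2,6-dien-1-ol | CC(C)=CCC/C(C)=C/CO | starting material
17 | tert-butyl{[(2E)-3,7-dimethylocta-2,6-dien-1-yl]oxy}dimethylsilane | CC(C)=CCC/C(C)=C/CO[Si](C)(C)C(C)(C)C | intermediate
18 | tert-butyl{[(2E)-5-(3,3-dimethyloxiran-2-yl)-3-methylpent-2-en-1-yl]oxy}dimethylsilane (racemic oxirane) | CC1(C)OC1CC/C(C)=C/CO[Si](C)(C)C(C)(C)C | intermediate
19 | (4E)-6-[(tert-butyldimethylsilyl)oxy]-4-methylhex-4-enal | O=CCC/C(C)=C/CO[Si](C)(C)C(C)(C)C | intermediate
20 | ethyl (2Z,6E)-8-[(tert-butyldimethylsilyl)oxy]-2-{(4R)-4-[(2S,4R)-5,5-dimethyl-4-(triethylsilyloxy)oxolan-2-yl]pentyl}-6-methylocta-2,6-dienoate | CCOC(=O)/C(=C\CC/C(C)=C/CO[Si](C)(C)C(C)(C)C)CCC[C@@H](C)[C@@H]1C[C@@H](O[Si](CC)(CC)CC)C(C)(C)O1 | intermediate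
21 | (2Z,6E)-8-[(tert-butyldimethylsilyl)oxy]-2-{(4R)-4-[(2S,4R)-5,5-dimethyl-4-(triethylsilyloxy)oxolan-2-yl]pentyl}-6-methylocta-2,6-dien-1-ol | OC/C(=C\CC/C(C)=C/CO[Si](C)(C)C(C)(C)C)CCC[C@@H](C)[C@@H]1C[C@@H](O[Si](CC)(CC)CC)C(C)(C)O1 | intermediate
22 | (2Z,6E)-8-[(tert-butyldimethylsilyl)oxy]-2-{(4R)-4-[(2S,4R)-5,5-dimethyl-4-(triethylsilyloxy)oxolan-2-yl]pentyl}-6-methylocta-2,6-dien-1-yl acetate | CC(=O)OC/C(=C\CC/C(C)=C/CO[Si](C)(C)C(C)(C)C)CCC[C@@H](C)[C@@H]1C[C@@H](O[Si](CC)(CC)CC)C(C)(C)O1 | intermediate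
23 | (2Z,6E)-8-hydroxy-2-{(4R)-4-[(2S,4R)-4-hydroxy-5,5-dimethyloxolan-2-yl]pentyl}-6-methylocta-2,6-dien-1-yl acetate | CC(=O)OC/C(=C\CC/C(C)=C/CO)CCC[C@@H](C)[C@@H]1C[C@@H](O)C(C)(C)O1 | target

**Step count and risks**

Total step count: 17. Longest linear sequence: 14 (steps 1–10 and 14–17); steps 11–13 form the side branch.

Steps most likely to fail:

1. Step 3. Ionisation of the dimethyl-substituted allylic system may end in proton loss (dienol) or a 1,2-hydride shift (β,γ-enone) in place of C–O bond formation, because closure needs the s-cis arrangement in which the cis-methyl group clashes with the oxirane. The fallback sets out from 2 and builds the same dihydrofuran by cyclisation of an allenol. Addition of prop-1-ynylmagnesium bromide (THF, −78 °C) should give the propargylic chlorohydrin (4R,5S,6R)-5-chloro-6,10-dimethylundec-9-en-2-yn-4-ol F1, and KOH/EtOH should close it to the alkynyl oxirane (2R,3R)-2-[(2R)-6-methylhept-5-en-2-yl]-3-(prop-1-yn-1-yl)oxirane F2. Copper-catalysed anti-SN2′ addition of MeMgBr (CuBr·SMe2, THF, −40 °C) should open the oxirane to the α-allenol (5R,6R)-2,6,10-trimethylundeca-2,3,9-trien-5-ol F3 with the C12–O bond intact. Silver(I)-catalysed 5-endo cyclisation of the allenol (AgNO3, acetone, rt) should then give 6, where the route is rejoined.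

2. Step 7. Trace acid may add the δ-hydroxyl of 10 to the enol ether (spiroketalisation), and metal-hydride double-bond migration to the exocyclic position would erode the C11 centre; face control is lost if the catalyst does not bind the C14 hydroxyl. The fallback sets out from 10 and replaces hydrogenation by an ionic reduction under stereoelectronic control. Both hydroxyls are silylated (TESOTf, 2,6-lutidine, −78 °C) to triethyl{[(4R)-4-[(4R)-5,5-dimethyl-4-(triethylsilyloxy)-4,5-dihydrofuran-2-yl]pentyl]oxy}silane F4. Et3SiH/CF3CO2H (CH2Cl2, −78 °C) should protonate the enol ether at C13 and reduce the cyclic oxocarbenium ion from the face cis to the C14 silyloxy group (inside attack on the envelope with a pseudoaxial 3-alkoxy group), giving the 3,5-trans oxolane triethyl{[(4R)-4-[(2S,4R)-5,5-dimethyl-4-(triethylsilyloxy)oxolan-2-yl]pentyl]oxy}silane F5. PPTS/MeOH at 0 °C should remove only the primary silyl group to give (4R)-4-[(2S,4R)-5,5-dimethyl-4-(triethylsilyloxy)oxolan-2-yl]pentan-1-ol F6, and iodination as in step 8 (I2, PPh3, imidazole) returns to the route at 13.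

3. Step 6. α-Metalation of the oxirane (carbenoid pathways, cleavage of the oxolane) may compete with the syn β-elimination, or the elimination may stall on the hindered bicycle. The fallback sets out from 6 and oxygenates C14 by an ene reaction. mCPBA (1.0 equiv, −20 °C) should epoxidise only the electron-rich side-chain alkene to (5R)-5-[(2R)-4-(3,3-dimethyloxiran-2-yl)butan-2-yl]-2,2-dimethyl-2,5-dihydrofuran F7. Dye-sensitised photo-oxygenation (O2, tetraphenylporphyrin, hν, CH2Cl2, 0 °C) should effect a Schenck ene reaction of the ring alkene: the only allylic hydrogen (C12–H) is abstracted and oxygen is delivered suprafacially to C14 on the face opposite the side chain, giving (3R)-5-[(2R)-4-(3,3-dimethyloxiran-2-yl)butan-2-yl]-2,2-dimethyl-2,3-dihydrofuran-3-yl hydroperoxide F8. PPh3 reduces it to (3R)-5-[(2R)-4-(3,3-dimethyloxiran-2-yl)butan-2-yl]-2,2-dimethyl-2,3-dihydrofuran-3-ol F9, which has no free δ-hydroxyl. Directed hydrogenation as in step 7 should give (3R,5S)-5-[(2R)-4-(3,3-dimethyloxiran-2-yl)butan-2-yl]-2,2-dimethyloxolan-3-ol F10; periodic acid cleaves the side-chain oxirane to (4R)-4-[(2S,4R)-4-hydroxy-5,5-dimethyloxolan-2-yl]pentanal F11, and NaBH4 returns to the route at 11.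

Further compounds
F1 | step 3 | (4R,5S,6R)-5-chloro-6,10-dimethylundec-9-en-2-yn-4-ol | CC(C)=CCC[C@@H](C)[C@@H]([C@H](O)C#CC)Cl
F2 | step 3 | (2R,3R)-2-[(2R)-6-methylhept-5-en-2-yl]-3-(prop-1-yn-1-yl)oxirane | CC(C)=CCC[C@@H](C)[C@H]1O[C@@H]1C#CC
F3 | step 3 | (5R,6R)-2,6,10-trimethylundeca-2,3,9-trien-5-ol | CC(C)=CCC[C@@H](C)[C@@H](O)C=C=C(C)C
F4 | step 7 | triethyl{[(4R)-4-[(4R)-5,5-dimethyl-4-(triethylsilyloxy)-4,5-dihydrofuran-2-yl]pentyl]oxy}silane | CC[Si](CC)(CC)OCCC[C@@H](C)C1=C[C@@H](O[Si](CC)(CC)CC)C(C)(C)O1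
F5 | step 7 | triethyl{[(4R)-4-[(2S,4R)-5,5-dimethyl-4-(triethylsilyloxy)oxolan-2-yl]pentyl]oxy}silane | CC[Si](CC)(CC)OCCC[C@@H](C)[C@@H]1C[C@@H](O[Si](CC)(CC)CC)C(C)(C)O1
F6 | step 7 | (4R)-4-[(2S,4R)-5,5-dimethyl-4-(triethylsilyloxy)oxolan-2-yl]pentan-1-ol | OCCC[C@@H](C)[C@@H]1C[C@@H](O[Si](CC)(CC)CC)C(C)(C)O1
F7 | step 6 | (5R)-5-[(2R)-4-(3,3-dimethyloxiran-2-yl)butan-2-yl]-2,2-dimethyl-2,5-dihydrofuran | CC1(C)OC1CC[C@@H](C)[C@@H]1C=CC(C)(C)O1
F8 | step 6 | (3R)-5-[(2R)-4-(3,3-dimethyloxiran-2-yl)butan-2-yl]-2,2-dimethyl-2,3-dihydrofuran-3-yl hydroperoxide | CC1(C)OC1CC[C@@H](C)C1=C[C@@H](OO)C(C)(C)O1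
F9 | step 6 | (3R)-5-[(2R)-4-(3,3-dimethyloxiran-2-yl)butan-2-yl]-2,2-dimethyl-2,3-dihydrofuran-3-ol | CC1(C)OC1CC[C@@H](C)C1=C[C@@H](O)C(C)(C)O1
F10 | step 6 | (3R,5S)-5-[(2R)-4-(3,3-dimethyloxiran-2-yl)butan-2-yl]-2,2-dimethyloxolan-3-ol | CC1(C)OC1CC[C@@H](C)[C@@H]1C[C@@H](O)C(C)(C)O1
F11 | step 6 | (4R)-4-[(2S,4R)-4-hydroxy-5,5-dimethyloxolan-2-yl]pentanal | O=CCC[C@@H](C)[C@@H]1C[C@@H](O)C(C)(C)O1
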